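**Plan**

1. Retrosynthesis: the C8 angelate ester is cut first, then the C1–H and C10–H bonds are traced back to a C1=C10 double bond. The resulting guaia-1(10),4-dien-3-one is cut at C1–C5, C2–C3 and C3–C4 (C3 leaves as CO), which opens both rings to an acyclic allene-yne. This is cut at the two C11–CH3 bonds, at C7–C8 and at C9–C10.
2. Enabling feature: the cyclopentenone (C1–C5, ketone C3, methyl on C4, C4=C5) is fused through C5–C1 to the seven-membered ring (C1, C5–C10), and C10 with its methyl is bonded to C1. This is the pattern left when an alkyne C4≡C5, the terminal π-bond C1=C2 of a 1,1-disubstituted allene C10=C1=C2 and CO are joined.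
3. Forward: the allene arm (C8, C9, C10, C1, C2) comes from a Johnson–Claisen rearrangement and is joined at C7–C8 to a hex-4-ynoyl imide (C4–C7, C11) by an aldol reaction. MeMgBr completes C11, one cyclocarbonylation closes the five- and the seven-membered ring together, and 1,6-reduction, desilylation and angeloylation finish.
4. Stereochemistry: C7 and C8 come from an Evans syn-aldol with (S)-4-benzyl-2-oxazolidinone. C10 comes from hydride addition to the dienone on the face opposite the C8 silyloxy group and the C7 side chain. C1 is set by equilibration through the dienolate to the more stable epimer.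

Key step: step 10

Remark: guaiane numbering (C3 ketone, C4=C5, C1/C5 ring fusion, C7 side chain C11, C8 ester oxygen, C10 methyl) is used for the atoms of all compounds, open-chain ones included; descriptors inside names follow each compound's own IUPAC numbering.

**Route**

Step 1
Reactants: 1 hex-4-ynoic acid; 2 (S)-4-benzyl-2-oxazolidinone
Product: 4 (4S)-4-benzyl-3-(hex-4-ynoyl)-1,3-oxazolidin-2-one, via mixed pivalic anhydride 3 (not isolated)
Conditions: PivCl, Et3N, THF, −20 °C; then LiCl, 2, −20 °C → rt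
Reagents that add atoms: none
Why: N-acylation of the oxazolidinone through a mixed anhydride (LiCl/Et3N protocol); the nitrogen should attack the unhindered hexynoyl carbonyl and not the tert-butyl-shielded pivaloyl carbonyl.

Step 2
Reactants: 5 but-2-yn-1-ol; 6 triethyl orthoacetate
Product: 9 ethyl 3-methylpenta-3,4-dienoate, via mixed orthoester 7 (not isolated), via ketene acetal 8 (not isolated)
Conditions: EtCO2H (cat.), excess 6, 140 °C, EtOH distilled off
Reagents that add atoms: none
Why: Johnson orthoester Claisen rearrangement; the [3,3] shift of the propargyl ketene acetal forms C9–C10 at the methyl-bearing alkyne carbon and turns the triple bond into the 1,1-disubstituted allene C10=C1=C2.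

Step 3
Reactants: 9 ethyl 3-methylpenta-3,4-dienoate
Product: 10 3-methylpenta-3,4-dien-1-ol
Conditions: LiAlH4, Et2O, 0 °C
Reagents that add atoms: none
Why: Hydride reduction of an ester to the primary alcohol; the isolated allene is inert to LiAlH4.

Step 4
Reactants: 10 3-methylpenta-3,4-dien-1-ol
Product: 11 3-methylpenta-3,4-dienal
Conditions: Dess–Martin periodinane, CH2Cl2, 0 °C → rt; filtered cold solution used at once
Reagents that add atoms: none
Why: Dess–Martin oxidation under base-free conditions should stop at the aldehyde without moving the allene into conjugation; the volatile product is kept in solution.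

Step 5
Reactants: 4 (4S)-4-benzyl-3-(hex-4-ynoyl)-1,3-oxazolidin-2-one; 11 3-methylpenta-3,4-dienal
Product: 14 (4S)-4-benzyl-3-[(2S,3R)-2-(but-2-yn-1-yl)-3-hydroxy-5-methylhepta-5,6-dienoyl]-1,3-oxazolidin-2-one, via boron enolate 12 (not isolated), via boron aldolate 13 (not isolated)
Conditions: Bu2BOTf, iPr2NEt, CH2Cl2, 0 °C; 11 (excess), −78 → 0 °C; then pH 7 buffer, MeOH, 30% H2O2, 0 °C
Reagents that add atoms: none
Why: Evans syn-aldol; the dibutylboron (Z)-enolate reacts through a closed chair (Zimmerman–Traxler) transition state in which the auxiliary carbonyl points away from the enolate oxygen and its benzyl group blocks one enolate face, so C7 (S) and C8 (R) should be set together as the 2S,3R syn adduct, with C–C bond formation at −78 °C expected to outrun enolisation of the β,γ-allenic aldehyde.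

Step 6
Reactants: 14 aldol adduct
Product: 15 methyl (2S,3R)-2-(but-2-yn-1-yl)-3-hydroxy-5-methylhepta-5,6-dienoate
Conditions: MeMgBr, MeOH (gives MeOMgBr), CH2Cl2, 0 °C
Reagents that add atoms: methanol (acting as MeOMgBr), SMILES CO
Why: Transesterification by exocyclic cleavage of the imide with MeOMgBr; the magnesium chelate of the β-hydroxy imide activates the acyl carbonyl and should hold back retro-aldol and epimerisation at C7, and the auxiliary is recovered.

Step 7
Reactants: 15 methyl (2S,3R)-2-(but-2-yn-1-yl)-3-hydroxy-5-methylhepta-5,6-dienoate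
Product: 16 methyl (2S,3R)-2-(but-2-yn-1-yl)-3-[(tert-butyldimethylsilyl)oxy]-5-methylhepta-5,6-dienoate
Conditions: TBSOTf, 2,6-lutidine, CH2Cl2, −78 → 0 °C
Reagents that add atoms: tert-butyldimethylsilyl triflate, SMILES CC(C)(C)[Si](C)(C)OS(=O)(=O)C(F)(F)F
Why: Silylation of the only hydroxyl with a silyl triflate and a hindered pyridine base, a standard protection that leaves ester, alkyne and allene alone.

Step 8
Reactants: 16 silyl ether methyl ester
Product: 18 (3S,4R)-3-(but-2-yn-1-yl)-4-[(tert-butyldimethylsilyl)oxy]-2,6-dimethylocta-6,7-dien-2-ol, via methyl ketone 17 (not isolated)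
Conditions: MeMgBr (3.5 equiv), THF, 0 °C → rt
Reagents that add atoms: methylmagnesium bromide, SMILES C[Mg]Br
Why: Double Grignard addition to the ester through the methyl ketone builds the C11 tertiary carbinol; carbonyl addition should be faster than deprotonation at C7, so the C7 configuration and the β-silyloxy group are kept.

Step 9
Reactants: 18 tertiary alcohol
Product: 19 (3S,4R)-3-(but-2-yn-1-yl)-4-[(tert-butyldimethylsilyl)oxy]-2,6-dimethylocta-6,7-dien-2-yl acetate (the allene-yne)
Conditions: Ac2O, DMAP (1 equiv), Et3N, CH2Cl2, 40 °C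
Reagents that add atoms: acetic anhydride, SMILES CC(=O)OC(C)=O
Why: DMAP-catalysed acylation (acylpyridinium transfer) of the only free hydroxyl; tertiary alcohols are acetylated under these conditions on warming, and silyl ether, allene and alkyne are inert.

Step 10
Reactants: 19 allene-yne
Product: 20 (7S,8R)-11-acetoxy-8-[(tert-butyldimethylsilyl)oxy]guaia-1(10),4-dien-3-one, i.e. 2-[(5S,6R)-6-[(tert-butyldimethylsilyl)oxy]-3,8-dimethyl-2-oxo-1,2,4,5,6,7-hexahydroazulen-5-yl]propan-2-yl acetate
Conditions: [Rh(CO)2Cl]2 (5–10 mol %), CO (1 atm), toluene (0.01 M), 90–110 °C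
Reagents that add atoms: carbon monoxide, SMILES [C-]#[O+]
Why: Monovalent rhodium binds the alkyne C4≡C5 and the terminal π-bond C1=C2 of the allene and couples them oxidatively to a rhodacyclopentene, which forms C5–C1; CO then inserts into a Rh–C bond and reductive elimination forms C2–C3 and C3–C4 and returns the catalyst. The closest known reaction type is the rhodium-catalysed allenic Pauson–Khand cyclocarbonylation of allene-ynes to 4-alkylidenecyclopentenones fused to seven-membered rings. The seven-membered ring closes in the cyclometallation, by exo bonding of alkyne carbon C5 to the central allene carbon C1 across the tether C6–C9 and C10, and the cyclopentenone closes as a [2+2+1] assembly of C4≡C5, C1=C2 and CO by insertion and reductive elimination. No stereocenter is created, and C7 and C8 on the tether are not touched. The step needs the distal and not the proximal allene π-bond to react and carbonylation to outrun ene-type cycloisomerisation: the rhodium carbonyl catalyst prefers the terminal π-bond, the proximal mode would have to make C10 quaternary, the vicinal C7/C8 substituents fold the chain, and the CO atmosphere intercepts the rhodacycle.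

Step 11
Reactants: 20 dienone
Product: 22 (1R,7S,8R,10S)-11-acetoxy-8-[(tert-butyldimethylsilyl)oxy]guai-4-en-3-one, via deconjugated ketone 21 (not isolated)
Conditions: [(Ph3P)CuH]6 (0.4 equiv), H2O (5 equiv), degassed toluene, rt; then DBU, CH2Cl2, rt
Reagents that add atoms: none
Why: Copper hydride 1,6-conjugate reduction; hydride should add to C10 of the linear dienone on the face opposite the C8 silyloxy group and the C7 side chain (setting 10S), water protonates the copper dienolate to the deconjugated ketone, and DBU moves the double bond back to C4=C5 while equilibrating C1 through the dienolate to the more stable epimer with H-1 anti to H-10 (1R).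

Step 12
Reactants: 22 silyl ether enone
Product: 23 (1R,7S,8R,10S)-11-acetoxy-8-hydroxyguai-4-en-3-one
Conditions: HF·pyridine, pyridine, THF, 0 °C → rt
Reagents that add atoms: none
Why: Desilylation driven by Si–F bond formation; the weakly acidic medium never generates the C8 alkoxide, so 1,3-migration of the C11 acetyl group to O8 should be avoided and the enone is untouched.

Step 13
Reactants: 23 (1R,7S,8R,10S)-11-acetoxy-8-hydroxyguai-4-en-3-one; 24 angelic acid
Product: 26 torilin, via mixed trichlorobenzoic anhydride 25 (not isolated)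
Conditions: 24, 2,4,6-Cl3C6H2COCl, Et3N, toluene, rt; then 23, 80 °C
Reagents that add atoms: none
Why: Yamaguchi-type esterification; the hindered trichlorobenzoyl carbonyl directs the C8 hydroxyl to the angeloyl carbonyl of the mixed anhydride, and leaving out DMAP and other nucleophilic catalysts should prevent Z-to-E isomerisation to the tiglate.

**Compound list**

1 | hex-4-ynoic acid | CC#CCCC(=O)O | starting material
2 | (S)-4-benzyl-2-oxazolidinone | O=C1N[C@@H](Cc2ccccc2)CO1 | starting material
3 | hex-4-ynoic pivalic anhydride | CC#CCCC(=O)OC(=O)C(C)(C)C | intermediate (not isolated)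
4 | (4S)-4-benzyl-3-(hex-4-ynoyl)-1,3-oxazolidin-2-one | CC#CCCC(=O)N1[C@@H](Cc2ccccc2)COC1=O | intermediate
5 | but-2-yn-1-ol | CC#CCO | starting material
6 | triethyl orthoacetate | CCOC(C)(OCC)OCC | starting material
7 | 1-(1,1-diethoxyethoxy)but-2-yne (mixed orthoester) | CCOC(C)(OCC)OCC#CC | intermediate (not isolated)
8 | 1-[(1-ethoxyethenyl)oxy]but-2-yne (ketene acetal) | C=C(OCC)OCC#CC | intermediate (not isolated)
9 | ethyl 3-methylpenta-3,4-dienoate | CCOC(=O)CC(C)=C=C | intermediate
10 | 3-methylpenta-3,4-dien-1-ol | OCCC(C)=C=C | intermediate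
11 | 3-methylpenta-3,4-dienal | O=CCC(C)=C=C | intermediate
12 | dibutylboron (Z)-enolate of 4 | CC#CC/C=C(\OB(CCCC)CCCC)N1[C@@H](Cc2ccccc2)COC1=O | intermediate (not isolated)
13 | O-dibutylboryl aldolate of 14 | CCCCB(CCCC)O[C@@H]([C@H](CC#CC)C(=O)N1[C@@H](Cc2ccccc2)COC1=O)CC(C)=C=C | intermediate (not isolated)
14 | (4S)-4-benzyl-3-[(2S,3R)-2-(but-2-yn-1-yl)-3-hydroxy-5-methylhepta-5,6-dienoyl]-1,3-oxazolidin-2-one | O[C@@H]([C@H](CC#CC)C(=O)N1[C@@H](Cc2ccccc2)COC1=O)CC(C)=C=C | intermediate
15 | methyl (2S,3R)-2-(but-2-yn-1-yl)-3-hydroxy-5-methylhepta-5,6-dienoate | O[C@@H]([C@H](CC#CC)C(=O)OC)CC(C)=C=C | intermediate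
16 | methyl (2S,3R)-2-(but-2-yn-1-yl)-3-[(tert-butyldimethylsilyl)oxy]-5-methylhepta-5,6-dienoate | CC(C)(C)[Si](C)(C)O[C@@H]([C@H](CC#CC)C(=O)OC)CC(C)=C=C | intermediate
17 | (3S,4R)-3-(but-2-yn-1-yl)-4-[(tert-butyldimethylsilyl)oxy]-6-methylocta-6,7-dien-2-one | CC(C)(C)[Si](C)(C)O[C@@H]([C@H](CC#CC)C(C)=O)CC(C)=C=C | intermediate (not isolated)
18 | (3S,4R)-3-(but-2-yn-1-yl)-4-[(tert-butyldimethylsilyl)oxy]-2,6-dimethylocta-6,7-dien-2-ol | CC(C)(C)[Si](C)(C)O[C@@H]([C@H](CC#CC)C(C)(C)O)CC(C)=C=C | intermediate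
19 | (3S,4R)-3-(but-2-yn-1-yl)-4-[(tert-butyldimethylsilyl)oxy]-2,6-dimethylocta-6,7-dien-2-yl acetate | CC(C)(C)[Si](C)(C)O[C@@H]([C@H](CC#CC)C(C)(C)OC(C)=O)CC(C)=C=C | intermediate
20 | (7S,8R)-11-acetoxy-8-[(tert-butyldimethylsilyl)oxy]guaia-1(10),4-dien-3-one | CC(C)(C)[Si](C)(C)O[C@@H]1CC(C)=C2CC(=O)C(C)=C2C[C@@H]1C(C)(C)OC(C)=O | intermediate
21 | (7S,8R,10S)-11-acetoxy-8-[(tert-butyldimethylsilyl)oxy]guai-1(5)-en-3-one, both C4 epimers | CC(C)(C)[Si](C)(C)O[C@@H]1C[C@H](C)C2=C(C[C@@H]1C(C)(C)OC(C)=O)C(C)C(=O)C2 | intermediate (not isolated)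
22 | (1R,7S,8R,10S)-11-acetoxy-8-[(tert-butyldimethylsilyl)oxy]guai-4-en-3-one | CC(C)(C)[Si](C)(C)O[C@@H]1C[C@H](C)[C@H]2CC(=O)C(C)=C2C[C@@H]1C(C)(C)OC(C)=O | intermediate
23 | (1R,7S,8R,10S)-11-acetoxy-8-hydroxyguai-4-en-3-one | O[C@@H]1C[C@H](C)[C@H]2CC(=O)C(C)=C2C[C@@H]1C(C)(C)OC(C)=O | intermediate
24 | angelic acid, (Z)-2-methylbut-2-enoic acid | C/C=C(/C)C(=O)O | starting material
25 | (Z)-2-methylbut-2-enoic 2,4,6-trichlorobenzoic anhydride | C/C=C(/C)C(=O)OC(=O)c1c(Cl)cc(Cl)cc1Cl | intermediate (not isolated)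
26 | torilin, (1R,7S,8R,10S)-11-acetoxy-3-oxoguai-4-en-8-yl (Z)-2-methylbut-2-enoate | C/C=C(/C)C(=O)O[C@@H]1C[C@H](C)[C@H]2CC(=O)C(C)=C2C[C@@H]1C(C)(C)OC(C)=O | target

**Count and risks**

Total steps: 13. Longest linear sequence: 12 steps (steps 2 to 13, from but-2-yn-1-ol and triethyl orthoacetate); step 1 is the side branch.

Step 11. Hydride may be delivered to C5 (1,4-mode) instead of C10, transfer to the fully substituted C10 may be slow, or the two faces of C10 may not be told apart well enough. Fallback, setting out from 20: the C1=C10 bond is hydrogenated over Pd/C (palladium on carbon; H2, 1 atm, EtOAc, rt). This should take up hydrogen at the more exposed, less electron-poor C1=C10 bond and add both hydrogens from the face opposite the C8 silyloxy group, giving the 1-epimer, (1S,7S,8R,10S)-11-acetoxy-8-[(tert-butyldimethylsilyl)oxy]guai-4-en-3-one F1. DBU in CH2Cl2 then inverts C1 through the dienolate, and the route is rejoined at 22.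

Step 5. The β,γ-allenic aldehyde may slip into conjugation under the amine base, or be lost on concentration, before it meets the enolate. Fallback, setting out from 4: the allene is built after the aldol from a non-volatile ynal.
- Purchased 1-methoxy-4-[(prop-2-yn-1-yloxy)methyl]benzene F2 is lithiated and opened onto ethylene oxide (n-BuLi, BF3·OEt2, THF, −78 °C) to give 5-[(4-methoxybenzyl)oxy]pent-3-yn-1-ol F3, which Dess–Martin periodinane oxidises to 5-[(4-methoxybenzyl)oxy]pent-3-ynal F4.
- The boron enolate 12 of 4 adds to F4 under the conditions of step 5 and gives, through the O-dibutylboryl aldolate F5, the adduct (4S)-4-benzyl-3-[(2S,3R)-2-(but-2-yn-1-yl)-3-hydroxy-7-[(4-methoxybenzyl)oxy]hept-5-ynoyl]-1,3-oxazolidin-2-one F6.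
- MeOMgBr gives methyl (2S,3R)-2-(but-2-yn-1-yl)-3-hydroxy-7-[(4-methoxybenzyl)oxy]hept-5-ynoate F7, and TBSOTf/2,6-lutidine gives methyl (2S,3R)-2-(but-2-yn-1-yl)-3-[(tert-butyldimethylsilyl)oxy]-7-[(4-methoxybenzyl)oxy]hept-5-ynoate F8.
- DDQ (CH2Cl2, pH 7 buffer) frees methyl (2S,3R)-2-(but-2-yn-1-yl)-3-[(tert-butyldimethylsilyl)oxy]-7-hydroxyhept-5-ynoate F9, and MsCl/Et3N gives methyl (2S,3R)-2-(but-2-yn-1-yl)-3-[(tert-butyldimethylsilyl)oxy]-7-[(methylsulfonyl)oxy]hept-5-ynoate F10.
- Anti-SN2′ substitution with the methylcopper reagent from MeMgBr, CuBr·SMe2 and LiBr (THF, −78 °C) turns the propargylic mesylate into the 1,1-disubstituted allene, and the route is rejoined at 16.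

Step 13. Acylation of the hindered C8 hydroxyl may be slow, the angeloyl unit may isomerise to the tigloyl unit on prolonged heating, or the C11 acetyl group may shift to O8. Fallback, setting out from 23: the Z-alkene is built on the molecule. Purchased ethyl 2-[bis(2,2,2-trifluoroethoxy)phosphoryl]propanoate F11 is saponified (LiOH, THF/H2O, 0 °C) to 2-[bis(2,2,2-trifluoroethoxy)phosphoryl]propanoic acid F12. This is coupled to the C8 hydroxyl of 23 (DCC, DMAP, CH2Cl2, rt) to give (1R,7S,8R,10S)-11-acetoxy-3-oxoguai-4-en-8-yl 2-[bis(2,2,2-trifluoroethoxy)phosphoryl]propanoate F13. Still–Gennari olefination (KN(SiMe3)2, 18-crown-6, THF, −78 °C, then acetaldehyde) should give the (Z)-2-methylbut-2-enoate and arrives at 26.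

Further compounds
F1 | step 11 | (1S,7S,8R,10S)-11-acetoxy-8-[(tert-butyldimethylsilyl)oxy]guai-4-en-3-one (1-epimer of 22) | CC(C)(C)[Si](C)(C)O[C@@H]1C[C@H](C)[C@@H]2CC(=O)C(C)=C2C[C@@H]1C(C)(C)OC(C)=O
F2 | step 5 | 1-methoxy-4-[(prop-2-yn-1-yloxy)methyl]benzene (purchased) | COc1ccc(COCC#C)cc1
F3 | step 5 | 5-[(4-methoxybenzyl)oxy]pent-3-yn-1-ol | COc1ccc(COCC#CCCO)cc1
F4 | step 5 | 5-[(4-methoxybenzyl)oxy]pent-3-ynal | COc1ccc(COCC#CCC=O)cc1
F5 | step 5 | O-dibutylboryl aldolate of F6 (not isolated) | CCCCB(CCCC)O[C@@H]([C@H](CC#CC)C(=O)N1[C@@H](Cc2ccccc2)COC1=O)CC#CCOCc1ccc(OC)cc1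
F6 | step 5 | (4S)-4-benzyl-3-[(2S,3R)-2-(but-2-yn-1-yl)-3-hydroxy-7-[(4-methoxybenzyl)oxy]hept-5-ynoyl]-1,3-oxazolidin-2-one | O[C@@H]([C@H](CC#CC)C(=O)N1[C@@H](Cc2ccccc2)COC1=O)CC#CCOCc1ccc(OC)cc1
F7 | step 5 | methyl (2S,3R)-2-(but-2-yn-1-yl)-3-hydroxy-7-[(4-methoxybenzyl)oxy]hept-5-ynoate | O[C@@H]([C@H](CC#CC)C(=O)OC)CC#CCOCc1ccc(OC)cc1
F8 | step 5 | methyl (2S,3R)-2-(but-2-yn-1-yl)-3-[(tert-butyldimethylsilyl)oxy]-7-[(4-methoxybenzyl)oxy]hept-5-ynoate | CC(C)(C)[Si](C)(C)O[C@@H]([C@H](CC#CC)C(=O)OC)CC#CCOCc1ccc(OC)cc1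
F9 | step 5 | methyl (2S,3R)-2-(but-2-yn-1-yl)-3-[(tert-butyldimethylsilyl)oxy]-7-hydroxyhept-5-ynoate | CC(C)(C)[Si](C)(C)O[C@@H]([C@H](CC#CC)C(=O)OC)CC#CCO
F10 | step 5 | methyl (2S,3R)-2-(but-2-yn-1-yl)-3-[(tert-butyldimethylsilyl)oxy]-7-[(methylsulfonyl)oxy]hept-5-ynoate | CC(C)(C)[Si](C)(C)O[C@@H]([C@H](CC#CC)C(=O)OC)CC#CCOS(C)(=O)=O
F11 | step 13 | ethyl 2-[bis(2,2,2-trifluoroethoxy)phosphoryl]propanoate (purchased) | CCOC(=O)C(C)P(=O)(OCC(F)(F)F)OCC(F)(F)F
F12 | step 13 | 2-[bis(2,2,2-trifluoroethoxy)phosphoryl]propanoic acid | OC(=O)C(C)P(=O)(OCC(F)(F)F)OCC(F)(F)F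
F13 | step 13 | (1R,7S,8R,10S)-11-acetoxy-3-oxoguai-4-en-8-yl 2-[bis(2,2,2-trifluoroethoxy)phosphoryl]propanoate, both epimers at the phosphonate carbon | CC(C(=O)O[C@@H]1C[C@H](C)[C@H]2CC(=O)C(C)=C2C[C@@H]1C(C)(C)OC(C)=O)P(=O)(OCC(F)(F)F)OCC(F)(F)F
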